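Time is what is in dispute in the east flask, whose readings look finished by 20.0 h.

| flask | starting complex | incoming ligand | leaving ligand | temperature | remark | time |
|---|---|---|---|---|---|---|
| east | 0.078 M | 1.8 equiv | 0.50 equiv | 20 °C | the very flask that is asked about, followed so far |  |
| south-west | 0.078 M | 3.6 equiv | 0.50 equiv | 15 °C | run made earlier |  |
| flask | 0.078 M | 1.80 equiv | 0.500 equiv | 20 °C |  | 2.5 d |

| run | time / h | complex with two exchanged / % | starting complex / % |
|---|---|---|---|
| east | 2.50 | 4.7 | 73.2 |
| east | 8.00 | 18.5 | 48.3 |
| east | 15.0 | 28.9 | 34.4 |
| east | 20.0 | 33.0 | 30.9 |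
| east | 30.0 | 34.4 | 26.0 |
| east | 40.0 | 33.3 | 25.3 |
| east | 50.0 | 33.2 | 24.3 |
| south-west | 6.00 | 23.3 | 41.2 |
| south-west | 12.0 | 44.0 | 22.0 |
| south-west | 20.0 | 54.8 | 13.5 |
| south-west | 25.0 | 58.3 | 11.6 |
| south-west | 30.0 | 59.2 | 9.5 |
| south-west | 40.0 | 60.5 | 8.5 |

(standard deviation of a reading: 0.5 percentage points)

- additions leave the volume as it is

- Thursday's: at 2.5 d take out 90% of the leaving ligand then present, then wait 5.0 d
- Tuesday's: at 2.5 d add incoming ligand, 50.0% of the amount charged, then wait 5.0 d
- Saturday's: at 2.5 d raise the temperature by 15 K, then wait 5.0 d
- Wednesday's: change nothing and wait 5.0 d more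

* complex with two exchanged, in percent of the starting complex first charged, at 2.5 d
* what to do for the largest gain in complex with two exchanged; "none" if nothing gains more than 2 percentage points (Thursday's / Tuesday's / Saturday's / Wednesday's / none)
* complex with two exchanged present, in percent of the starting complex first charged, after Saturday's
* complex with two exchanged present, in percent of the starting complex first charged, after Wednesday's

Two chemists read these columns differently. The first watches complex with two exchanged, which stands at 34.4%, 33.3% and 33.2% in the last readings of the east run. He adds that in the south-west run [starting complex] + [complex with two exchanged] reads 69.9% at 25.0 h and 69.0% at 40.0 h. So he calls the flask an equilibrium, and on his view further waiting moves nothing.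

The second chemist adds the same two species in the east run. Their sum falls from 63.9% at 20.0 h to 57.5% at 50.0 h, a drop of 6.4 percentage points, larger than the scatter of 0.5 points on a reading. So she takes the flat stretch for a slow slide, kinetic rather than thermodynamic control, and she names one quantity for it. The leak constant is the fractional loss of that sum per unit time, read between those two readings: 0.0844 /d.

My own reckoning follows her. Sliding on from the last reading at that constant, complex with two exchanged stands near 32.1% at 2.5 d, and near 21.0% after Wednesday's.

The forecast takes the first chemist's side, “The east run has levelled off by about 40 h, so 2.5 d is equilibrium”, and gives 33.3% now, Thursday's as best, 30% after Saturday's and 33.2% after Wednesday's.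

The flask gives 32.0% at 2.5 d, 1.17% after Saturday's and 18.4% after Wednesday's, and Thursday's is best, with a gain of 5 points. At 2.5 d it holds 18.6% of side product, which the readings never showed, and the leak constant, laid on the whole charge from the start, gives 19.0% of that charge lost by the same time. The first chemist keeps the span from 0.549 d to 4.10 d, the nearest times at which the answer has moved by 5 points.

    complex with one exchanged + incoming ligand ⇌ leaving ligand + complex with two exchanged (K = 3.70, k = 1.10 /M/h, Ea = 64.0 kJ/mol, ΔH = 2.00 kJ/mol)
    complex with two exchanged → over-reaction product (k = 9.80 × 10⁻⁶ /h, Ea = 110 kJ/mol)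
    complex with one exchanged → side product (k = 0.0110 /h, Ea = 96.0 kJ/mol)
    starting complex + incoming ligand ⇌ leaving ligand + complex with one exchanged (K = 4.20, k = 0.970 /M/h, Ea = 51.0 kJ/mol, ΔH = −13.0 kJ/mol)
    2 incoming ligand → homo dimer (k = 0.0500 /M/h, Ea = 69.0 kJ/mol)
    (constants at 20 °C)

In the neighbouring flask with 4.50 equiv of incoming ligand, the leak constant, carried over unchanged and laid on the whole charge in the same way, again gives 19.0% lost by 2.5 d. The computed side product in that flask is 14.8%, less than this reckoning, beside 56.0% of complex with two exchanged.

The readings come from a simulation from invented constants.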